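**Retrosynthetic overview**

1. The ten-membered ring is closed last, at C9–C10, by intramolecular Ni/Cr coupling of a (Z)-vinyl iodide with the C9 aldehyde; O9 acetylation and desilylation follow.
2. The seco compound comes from a C4=C5 Wittig reaction of a formyl-stabilised ylide (C1–C4, C10, C14, C15) with a lactol–aldehyde; the trans α-methylene lactone then closes from the C6 hydroxyl onto the acrylate ester.
3. The lactol–aldehyde comes from ozonolysis of a cyclopentene mono-(S)-2-methylbutanoate, whose free hydroxyl masks one of the two new aldehydes (C9) as a lactol.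
4. The monoester comes from catalytic desymmetrising acylation of a meso cyclopent-4-ene-1,3-diol (fixes C6, C7, C8), made by Luche reduction after a Piancatelli rearrangement (furan to trans-4-hydroxy-5-substituted cyclopentenone) of the furfural/methyl acrylate Baylis–Hillman adduct.
5. Ring order: furan, then cyclopentene (temporary carbocycle, later cleaved), then γ-lactone, then the ten-membered carbocycle.

Assumption: (2S)-2-methylbutanoic anhydride, 5-chloropent-1-yne and both enantiomers of benzotetramisole (BTM) are taken as purchasable; racemic 3 and 4 are drawn as one enantiomer; germacrane numbering (C1–C15, lactone carbonyl C12) is used for atoms of the target.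

**Route**

Step 1
Reactants: 1 furfural; 2 methyl acrylate
Product: 3 methyl 2-[furan-2-yl(hydroxy)methyl]prop-2-enoate (racemic)
Conditions: DABCO (0.5 equiv), neat, rt, 3 d
Reagents that add atoms: none
Why: Morita–Baylis–Hillman reaction of the very electrophilic furfural with the DABCO–acrylate zwitterion joins C7 to the complete C11–C13 acrylate unit; the carbinol stereocentre is destroyed in step 2, so the racemate is used.

Step 2
Reactants: 3
Product: 4 methyl 2-[(1RS,2SR)-2-hydroxy-5-oxocyclopent-3-en-1-yl]prop-2-enoate (racemic; hydroxyl trans to the acrylate unit)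
Conditions: Dy(OTf)3 (10 mol %), t-BuOH/H2O 5:1, 80 °C
Reagents that add atoms: water, O
Why: Proposed new method: Piancatelli rearrangement of a Baylis–Hillman carbinol, in which Lewis-acid ionisation gives a furan-stabilised cation, water adds at furan C5, the ring opens to a 1-hydroxypentadienyl cation and conrotatory 4π electrocyclisation sets the C6/C7 trans relationship; the SN2′-transposed primary allylic alcohol that acid may also form re-ionises to the same delocalised cation and is drained by the irreversible ring closure; the closest known reaction is the Dy(OTf)3- or ZnCl2-catalysed Piancatelli rearrangement of alkyl- and aryl(2-furyl)carbinols.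

Step 3
Reactants: 4
Product: 5 methyl 2-[(1r,2R,5S)-2,5-dihydroxycyclopent-3-en-1-yl]prop-2-enoate (meso; both hydroxyls trans to the acrylate unit)
Conditions: NaBH4, CeCl3·7H2O, MeOH, −78 °C
Reagents that add atoms: none
Why: Luche 1,2-reduction, in which the small cerium-modified hydride is expected to attack anti to the C6 oxygen (as with 4-oxygenated cyclopentenones) and give the C8 alcohol cis to the C6 hydroxyl and trans to the C7 substituent, so that both enantiomers of 4 converge on one meso diol.

Step 4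
Reactants: 5; 6 (2S)-2-methylbutanoic anhydride
Product: 7 methyl 2-[(1S,2R,5S)-2-hydroxy-5-{[(2S)-2-methylbutanoyl]oxy}cyclopent-3-en-1-yl]prop-2-enoate
Conditions: BTM (5 mol %) as the enantiomer that leads to 7, i-Pr2NEt, Na2SO4, CHCl3, −20 °C
Reagents that add atoms: none
Why: Enantioselective acyl-transfer desymmetrisation of a meso diol (Birman amidine-type catalysis with an α-branched anhydride), in which the catalyst acylates the allylic carbinol whose alkene/alkyl arrangement matches the fast-reacting enantiomer of 1-arylalkanols; this fixes C6, C7 and C8 absolutely and installs the C8 ester of the target (a pilot run shows the sense of induction).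

Step 5
Reactants: 8 5-chloropent-1-yne
Product: 9 6-chlorohex-2-yn-1-ol
Conditions: n-BuLi, THF, −78 °C; (CH2O)n, −78 °C to rt
Reagents that add atoms: formaldehyde (from paraformaldehyde), C=O
Why: Hydroxymethylation of a lithium acetylide adds C14; the primary chloride is untouched at low temperature.

Step 6
Reactants: 9
Product: 11 (2Z)-6-chloro-2-iodohex-2-en-1-ol, via vinylstannane 10 (not isolated)
Conditions: [Cp*RuCl]4 (1.5 mol %), Bu3SnH, CH2Cl2, rt; then I2, 0 °C
Reagents that add atoms: tributylstannane (its tin stays only in 10), CCCC[SnH](CCCC)CCCC; iodine, [I][I]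
Why: Hydroxyl-directed ruthenium-catalysed trans-hydrostannation (Fürstner) places tin on the alkyne carbon next to the carbinol with anti addition, and iododestannylation with retention gives the iodide cis to the C2 chain, which is the geometry of the C1=C10 bond of the target.

Step 7
Reactants: 11
Product: 12 tert-butyl{[(2Z)-6-chloro-2-iodohex-2-en-1-yl]oxy}dimethylsilane
Conditions: TBSCl, imidazole, CH2Cl2, rt
Reagents that add atoms: tert-butyl(chloro)dimethylsilane, CC(C)(C)[Si](C)(C)Cl
Why: Standard silylation protects the C14 hydroxyl for ylide formation and for the later selective O9 acetylation.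

Step 8
Reactants: 12
Product: 13 [(4Z)-6-{[tert-butyl(dimethyl)silyl]oxy}-5-iodohex-4-en-1-yl](triphenyl)phosphonium iodide
Conditions: PPh3, NaI, MeCN, reflux
Reagents that add atoms: triphenylphosphine, c1ccc(cc1)P(c1ccccc1)c1ccccc1; sodium iodide, [Na+].[I-]
Why: Finkelstein-assisted SN2 quaternisation of the primary chloride; the vinyl iodide does not react with PPh3 without a metal catalyst.

Step 9
Reactants: 13
Product: 15 (5Z)-7-{[tert-butyl(dimethyl)silyl]oxy}-6-iodo-2-(triphenyl-λ5-phosphanylidene)hept-5-enal, via phosphonium ylide 14 (not isolated)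
Conditions: NaN(SiMe3)2 (2.1 equiv), THF, −78 to 0 °C; HCO2Et, −78 °C to rt
Reagents that add atoms: ethyl formate, CCOC=O
Why: C-formylation of a non-stabilised ylide (Trippett acylation) adds C15 at the aldehyde level and gives a storable formyl-stabilised ylide; the amide base avoids iodine–lithium exchange.

Step 10
Reactants: 7; 15
Product: 18 lactol enal [oxolane with C5-hydroxyl (anomers) carrying the (1E,5Z)-2-formyl-6-iodo-7-silyloxyhepta-1,5-dienyl chain at C2], via ozonide 16 (not isolated), via lactol aldehyde 17 (not isolated)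
Conditions: O3, CH2Cl2, −78 °C (Sudan Red 7B end-point); Me2S, −78 °C to rt; then 15 (1.1 equiv), PhMe, 60 °C
Reagents that add atoms: ozone, [O-][O+]=O
Why: Dye-indicated ozonolysis cleaves the isolated ring alkene in preference to the conjugated acrylate; the free C6 hydroxyl immediately captures the C9 aldehyde as a five-membered lactol, so only the C5 aldehyde undergoes the Wittig reaction, and the stabilised ylide gives the (E)-enal (CHO trans to C6), which is the ring-cis C4=C5 geometry.

Step 11
Reactants: 18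
Product: 19 lactol allylic alcohol [as 18 with CH2OH (C15) in place of CHO]
Conditions: NaBH4, CeCl3·7H2O, MeOH, −78 °C, 15 min
Reagents that add atoms: none
Why: Luche 1,2-reduction of the enal is fast at −78 °C, whereas the lactol, the acrylate, both esters and the vinyl iodide are inert under these conditions.

Step 12
Reactants: 19
Product: 20 (1R)-1-[(2R,3S)-2-[(1E,5Z)-7-{[tert-butyl(dimethyl)silyl]oxy}-2-(hydroxymethyl)-6-iodohepta-1,5-dien-1-yl]-4-methylidene-5-oxooxolan-3-yl]-2-oxoethyl (2S)-2-methylbutanoate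
Conditions: PPTS (10 mol %), 5 Å MS, PhMe, 50 °C
Reagents that add atoms: none
Why: Acid-catalysed ring–chain tautomerism exposes the C6 hydroxyl, which lactonises onto the acrylate ester (intramolecular transesterification driven by removal of methanol); this forms the trans-disposed α-methylene-γ-lactone from the existing C6/C7 centres and releases the C9 aldehyde.

Step 13
Reactants: 20
Product: 21 macrocyclic diol [ten-membered ring; 9S-hydroxyl; C15 hydroxyl free; C14 silyl ether]
Conditions: CrCl2 (8 equiv), NiCl2 (1 mol %), DMSO/THF, rt, 0.002 M, slow addition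
Reagents that add atoms: none
Why: Intramolecular Nozaki–Hiyama–Kishi coupling, in which the alkenylchromium formed with retention of the Z geometry adds to the aldehyde anti to the C8 acyloxy group (polar Felkin–Anh) and sets 9S; the two ring-cis alkenes and the trans lactone pre-organise the chain, and free hydroxyls, esters and the methylene lactone are tolerated.

Step 14
Reactants: 21
Product: 23 bis-silyl ether acetate [as the target with both primary hydroxyls as TBS ethers], via bis-silyl ether alcohol 22 (not isolated)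
Conditions: TBSCl (1.1 equiv), imidazole, CH2Cl2, 0 °C; then Ac2O, DMAP, pyridine, rt
Reagents that add atoms: tert-butyl(chloro)dimethylsilane, CC(C)(C)[Si](C)(C)Cl; acetic anhydride, CC(=O)OC(C)=O
Why: The primary allylic C15 hydroxyl is silylated much faster than the hindered secondary C9 hydroxyl, which is then acetylated (DMAP acyl transfer) before the neighbouring C8 ester can migrate.

Step 15
Reactants: 23
Product: 24 CNP0207247.12 (target)
Conditions: HF·pyridine, THF/pyridine, 0 °C to rt
Reagents that add atoms: none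
Why: Fluoride desilylation under buffered acidic conditions frees both primary allylic alcohols without base-promoted acetyl migration or conjugate addition to the methylene lactone.

**Compound list**

1 | furfural (furan-2-carbaldehyde) | O=Cc1ccco1 | starting material
2 | methyl acrylate | C=CC(=O)OC | starting material
3 | methyl 2-[furan-2-yl(hydroxy)methyl]prop-2-enoate (racemic) | C=C(C(=O)OC)C(O)c1ccco1 | intermediate
4 | methyl 2-[(1RS,2SR)-2-hydroxy-5-oxocyclopent-3-en-1-yl]prop-2-enoate (racemic, trans; one enantiomer drawn) | C=C(C(=O)OC)[C@H]1[C@H](O)C=CC1=O | intermediate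
5 | methyl 2-[(1r,2R,5S)-2,5-dihydroxycyclopent-3-en-1-yl]prop-2-enoate (meso) | C=C(C(=O)OC)[C@H]1[C@H](O)C=C[C@@H]1O | intermediate
6 | (2S)-2-methylbutanoic anhydride | CC[C@H](C)C(=O)OC(=O)[C@@H](C)CC | starting material
7 | methyl 2-[(1S,2R,5S)-2-hydroxy-5-{[(2S)-2-methylbutanoyl]oxy}cyclopent-3-en-1-yl]prop-2-enoate | C=C(C(=O)OC)[C@H]1[C@H](O)C=C[C@@H]1OC(=O)[C@@H](C)CC | intermediate
8 | 5-chloropent-1-yne | C#CCCCCl | starting material
9 | 6-chlorohex-2-yn-1-ol | OCC#CCCCCl | intermediate
10 | (2Z)-6-chloro-2-(tributylstannyl)hex-2-en-1-ol (not isolated) | ClCCC/C=C(\[Sn](CCCC)(CCCC)CCCC)CO | intermediate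
11 | (2Z)-6-chloro-2-iodohex-2-en-1-ol | ClCCC/C=C(\I)CO | intermediate
12 | tert-butyl{[(2Z)-6-chloro-2-iodohex-2-en-1-yl]oxy}dimethylsilane | ClCCC/C=C(\I)CO[Si](C)(C)C(C)(C)C | intermediate
13 | [(4Z)-6-{[tert-butyl(dimethyl)silyl]oxy}-5-iodohex-4-en-1-yl](triphenyl)phosphonium iodide | [I-].CC(C)(C)[Si](C)(C)OC/C(I)=C/CCC[P+](c1ccccc1)(c1ccccc1)c1ccccc1 | intermediate
14 | tert-butyl(dimethyl){[(2Z)-2-iodo-6-(triphenyl-λ5-phosphanylidene)hex-2-en-1-yl]oxy}silane (not isolated) | CC(C)(C)[Si](C)(C)OC/C(I)=C/CCC=P(c1ccccc1)(c1ccccc1)c1ccccc1 | intermediate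
15 | (5Z)-7-{[tert-butyl(dimethyl)silyl]oxy}-6-iodo-2-(triphenyl-λ5-phosphanylidene)hept-5-enal | O=CC(CC/C=C(\I)CO[Si](C)(C)C(C)(C)C)=P(c1ccccc1)(c1ccccc1)c1ccccc1 | intermediate
16 | secondary ozonide of 7 (6,7,8-trioxabicyclo[3.2.1]octane; other centres as in 7; not isolated) | O[C@@H]1C2OOC(O2)[C@H](OC(=O)[C@@H](C)CC)[C@H]1C(=C)C(=O)OC | intermediate
17 | methyl 2-[(2S,3S,4R)-2-formyl-5-hydroxy-4-{[(2S)-2-methylbutanoyl]oxy}oxolan-3-yl]prop-2-enoate (anomer mixture; not isolated) | O=C[C@H]1OC(O)[C@H](OC(=O)[C@@H](C)CC)[C@H]1C(=C)C(=O)OC | intermediate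
18 | methyl 2-[(2R,3S,4R)-2-[(1E,5Z)-7-{[tert-butyl(dimethyl)silyl]oxy}-2-formyl-6-iodohepta-1,5-dien-1-yl]-5-hydroxy-4-{[(2S)-2-methylbutanoyl]oxy}oxolan-3-yl]prop-2-enoate | O=C/C(CC/C=C(\I)CO[Si](C)(C)C(C)(C)C)=C/[C@H]1OC(O)[C@H](OC(=O)[C@@H](C)CC)[C@H]1C(=C)C(=O)OC | intermediate
19 | methyl 2-[(2R,3S,4R)-2-[(1E,5Z)-7-{[tert-butyl(dimethyl)silyl]oxy}-2-(hydroxymethyl)-6-iodohepta-1,5-dien-1-yl]-5-hydroxy-4-{[(2S)-2-methylbutanoyl]oxy}oxolan-3-yl]prop-2-enoate | OC/C(CC/C=C(\I)CO[Si](C)(C)C(C)(C)C)=C/[C@H]1OC(O)[C@H](OC(=O)[C@@H](C)CC)[C@H]1C(=C)C(=O)OC | intermediate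
20 | (1R)-1-[(2R,3S)-2-[(1E,5Z)-7-{[tert-butyl(dimethyl)silyl]oxy}-2-(hydroxymethyl)-6-iodohepta-1,5-dien-1-yl]-4-methylidene-5-oxooxolan-3-yl]-2-oxoethyl (2S)-2-methylbutanoate | C=C1C(=O)O[C@H](/C=C(/CO)CC/C=C(\I)CO[Si](C)(C)C(C)(C)C)[C@H]1[C@@H](OC(=O)[C@@H](C)CC)C=O | intermediate
21 | (3aS,4R,5S,6Z,10E,11aR)-6-({[tert-butyl(dimethyl)silyl]oxy}methyl)-5-hydroxy-10-(hydroxymethyl)-3-methylidene-2-oxo-2,3,3a,4,5,8,9,11a-octahydrocyclodeca[b]furan-4-yl (2S)-2-methylbutanoate | C=C1C(=O)O[C@@H]2/C=C(/CO)CC/C=C(/CO[Si](C)(C)C(C)(C)C)[C@H](O)[C@H](OC(=O)[C@@H](C)CC)[C@@H]12 | intermediate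
22 | (3aS,4R,5S,6Z,10E,11aR)-6,10-bis({[tert-butyl(dimethyl)silyl]oxy}methyl)-5-hydroxy-3-methylidene-2-oxo-2,3,3a,4,5,8,9,11a-octahydrocyclodeca[b]furan-4-yl (2S)-2-methylbutanoate (not isolated) | C=C1C(=O)O[C@@H]2/C=C(/CO[Si](C)(C)C(C)(C)C)CC/C=C(/CO[Si](C)(C)C(C)(C)C)[C@H](O)[C@H](OC(=O)[C@@H](C)CC)[C@@H]12 | intermediate
23 | (3aS,4R,5S,6Z,10E,11aR)-5-(acetyloxy)-6,10-bis({[tert-butyl(dimethyl)silyl]oxy}methyl)-3-methylidene-2-oxo-2,3,3a,4,5,8,9,11a-octahydrocyclodeca[b]furan-4-yl (2S)-2-methylbutanoate | C=C1C(=O)O[C@@H]2/C=C(/CO[Si](C)(C)C(C)(C)C)CC/C=C(/CO[Si](C)(C)C(C)(C)C)[C@H](OC(C)=O)[C@H](OC(=O)[C@@H](C)CC)[C@@H]12 | intermediate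
24 | CNP0207247.12: (3aS,4R,5S,6Z,10E,11aR)-5-(acetyloxy)-6,10-bis(hydroxymethyl)-3-methylidene-2-oxo-2,3,3a,4,5,8,9,11a-octahydrocyclodeca[b]furan-4-yl (2S)-2-methylbutanoate (germacrane numbering 6R,7S,8R,9S; both ring alkenes cis within the ring) | C=C1C(=O)O[C@@H]2/C=C(/CO)CC/C=C(/CO)[C@H](OC(C)=O)[C@H](OC(=O)[C@@H](C)CC)[C@@H]12 | target

**Step count and risks**

Total step count: 15 (steps 1–4 core, steps 5–9 ylide 15, steps 10–15 union and endgame).
Longest linear sequence: 11 steps (8 to 24 through steps 5–15); from furfural the sequence is 10 steps.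

Most likely to fail, with one fallback each:

Step 2 (acid may divert 3 into the transposed allylic alcohol, or the doubly activated C7–H of 4 may isomerise). The fallback sets out from 3 and comes back at 4, reaching the cyclopentenone by oxidative furan opening and aldol closure, so no cation is formed next to the acrylate. Acetylation of 3 (Ac2O, DMAP) gives methyl 2-[(acetyloxy)(furan-2-yl)methyl]prop-2-enoate F1. DABCO followed by NaBH4 in THF/H2O (SN2′–SN2′ hydride delivery) gives methyl 2-(furan-2-ylmethyl)prop-2-enoate F2. NBS/NaHCO3 in aqueous acetone at −20 °C opens the furan to methyl (5Z)-2-methylidene-4,7-dioxohept-5-enoate F3. Intramolecular aldol addition of the doubly activated methylene onto the aldehyde in pH 7.4 phosphate buffer then gives 4 (trans by equilibration).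

Step 10 (ozone may touch the acrylate, and the hot formyl-ylide Wittig may not discriminate cleanly between the free aldehyde and the lactol). The fallback sets out from 7 and comes back at 18. Catalytic dihydroxylation (OsO4, N-methylmorpholine N-oxide) gives the ring cis-diol of 7, F4, with the new hydroxyls on the face of the acrylate substituent. NaIO4 cleavage gives the same lactol aldehyde 17. In place of 15, the more nucleophilic amide-stabilised ylide (5Z)-7-{[tert-butyl(dimethyl)silyl]oxy}-6-iodo-N-methoxy-N-methyl-2-(triphenyl-λ5-phosphanylidene)hept-5-enamide F5 is used, made from 13 with NaN(SiMe3)2 and N-methoxy-N-methylcarbamoyl chloride. It reacts with 17 at room temperature to give the (E)-configured unsaturated Weinreb amide lactol F6. Cp2Zr(H)Cl in THF then reduces the amide chemoselectively to enal 18.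

Step 13 (ring closure has precedent, but the C9 configuration is decided by the macrocyclic transition state and may be wrong or mixed). The fallback sets out from 21 and comes back at 22, replacing substrate control in the C–C bond formation by reagent control in a ketone reduction. The mixture of 21 and its 9-epimer, the (9R)-macrocyclic diol F7, is silylated as in the first half of step 14, giving 22 and the (9R)-bis-silyl ether alcohol F8. Dess–Martin periodinane converts both into the macrocyclic C9 enone F9. Reduction with (S)-Me-CBS oxazaborolidine and catecholborane (Corey model with the alkenyl group as the large substituent; the antipodal catalyst if the ring overrides it) returns 22 as the single 9S alcohol.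

**Further compounds**

F1 | step 2 | methyl 2-[(acetyloxy)(furan-2-yl)methyl]prop-2-enoate (racemic) | C=C(C(=O)OC)C(OC(C)=O)c1ccco1
F2 | step 2 | methyl 2-(furan-2-ylmethyl)prop-2-enoate | C=C(Cc1ccco1)C(=O)OC
F3 | step 2 | methyl (5Z)-2-methylidene-4,7-dioxohept-5-enoate | C=C(CC(=O)/C=C\C=O)C(=O)OC
F4 | step 10 | ring cis-diol of 7: methyl 2-[2,3,4-trihydroxy-5-{[(2S)-2-methylbutanoyl]oxy}cyclopentyl]prop-2-enoate with the two new hydroxyls cis to the acrylate unit | C=C(C(=O)OC)[C@H]1[C@H](O)[C@@H](O)[C@@H](O)[C@@H]1OC(=O)[C@@H](C)CC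
F5 | step 10 | (5Z)-7-{[tert-butyl(dimethyl)silyl]oxy}-6-iodo-N-methoxy-N-methyl-2-(triphenyl-λ5-phosphanylidene)hept-5-enamide | CON(C)C(=O)C(CC/C=C(\I)CO[Si](C)(C)C(C)(C)C)=P(c1ccccc1)(c1ccccc1)c1ccccc1
F6 | step 10 | lactol Weinreb amide: as 18 with C(=O)N(OMe)Me in place of CHO | CON(C)C(=O)/C(CC/C=C(\I)CO[Si](C)(C)C(C)(C)C)=C/[C@H]1OC(O)[C@H](OC(=O)[C@@H](C)CC)[C@H]1C(=C)C(=O)OC
F7 | step 13 | (9R)-epimer of 21 (cyclodeca[b]furan numbering 5R) | C=C1C(=O)O[C@@H]2/C=C(/CO)CC/C=C(/CO[Si](C)(C)C(C)(C)C)[C@@H](O)[C@H](OC(=O)[C@@H](C)CC)[C@@H]12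
F8 | step 13 | (9R)-epimer of 22 (cyclodeca[b]furan numbering 5R) | C=C1C(=O)O[C@@H]2/C=C(/CO[Si](C)(C)C(C)(C)C)CC/C=C(/CO[Si](C)(C)C(C)(C)C)[C@@H](O)[C@H](OC(=O)[C@@H](C)CC)[C@@H]12
F9 | step 13 | C9 ketone of 22: (3aS,4R,6Z,10E,11aR)-6,10-bis({[tert-butyl(dimethyl)silyl]oxy}methyl)-3-methylidene-2,5-dioxo-2,3,3a,4,5,8,9,11a-octahydrocyclodeca[b]furan-4-yl (2S)-2-methylbutanoate | C=C1C(=O)O[C@@H]2/C=C(/CO[Si](C)(C)C(C)(C)C)CC/C=C(/CO[Si](C)(C)C(C)(C)C)C(=O)[C@H](OC(=O)[C@@H](C)CC)[C@@H]12
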